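**Retrosynthetic overview**
1. Target 25 ⇐ hexa-MOM ether 24 by global MOM removal.
2. 24 ⇐ cyclohexenyl–aryl bond: stereoinvertive Pd-catalysed allyl–aryl coupling of allylic acetate 16 with benzofuranyl boronate 23. This turns an endo Diels–Alder adduct into the all-trans ("exo") skeleton.
3. 16 ⇐ asymmetric endo Diels–Alder reaction of MOM-protected morachalcone A (13) with (E)-1-acetoxy-3-methylbutadiene (15), which forms the cyclohexene. 13 ⇐ Claisen–Schmidt condensation of ketone 9 and aldehyde 12, both from resorcinol.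
4. 23 ⇐ Miyaura borylation of 22 ⇐ site-selective Suzuki coupling of 2,5-dibromobenzofuran 20 with boronate 21 (Ir C–H borylation of 2). Furan ring ⇐ Cu-catalysed cyclisation of gem-dibromoalkene 19.
5. Ring order: the benzofuran (step 13) and the cyclohexene (step 9) are built independently and joined in step 17.

The VANOL enantiomer for step 9 is chosen so that its boron complex exposes the chalcone face that gives the (5S,6R) centres of 16.

**Route**

Step 1
Reactants: 1 resorcinol
Product: 2 1,3-bis(methoxymethoxy)benzene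
Conditions: MOMCl (2.5 equiv), i-Pr2NEt (3 equiv), CH2Cl2, 0 °C → rt
Reagents that add atoms: chloromethyl methyl ether (MOMCl) COCCl
Why: O-alkylation of both phenols gives the bis-MOM ether, whose acetal oxygens later direct ortho-lithiation; no stereocentre is involved.

Step 2
Reactants: 2 1,3-bis(methoxymethoxy)benzene; 3 prenyl bromide
Product: 5 1,3-bis(methoxymethoxy)-2-(3-methylbut-2-en-1-yl)benzene, via [2,6-bis(methoxymethoxy)phenyl]lithium 4 (not isolated)
Conditions: n-BuLi (1.1 equiv), THF, 0 °C → rt, 1 h; CuBr·SMe2 (10 mol %), then 3, −78 °C → rt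
Reagents that add atoms: none
Why: Directed ortho-metalation takes place at the C–H flanked by both OMOM groups, and Cu-catalysed SN2 allylation of the aryllithium puts the prenyl group between the two oxygens.

Step 3
Reactants: 5 1,3-bis(methoxymethoxy)-2-(3-methylbut-2-en-1-yl)benzene; 6 N-methoxy-N-methylacetamide
Product: 8 1-[2,4-bis(methoxymethoxy)-3-(3-methylbut-2-en-1-yl)phenyl]ethan-1-one, via [2,4-bis(methoxymethoxy)-3-(3-methylbut-2-en-1-yl)phenyl]lithium 7 (not isolated)
Conditions: n-BuLi (1.2 equiv), TMEDA, THF, −20 → 0 °C; then 6, −78 → 0 °C; H2O quench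
Reagents that add atoms: none
Why: A second OMOM-directed ortho-metalation followed by Weinreb amide acylation gives the methyl ketone without over-addition, because the chelated tetrahedral intermediate survives until the quench.

Step 4
Reactants: 8 1-[2,4-bis(methoxymethoxy)-3-(3-methylbut-2-en-1-yl)phenyl]ethan-1-one
Product: 9 1-[2-hydroxy-4-(methoxymethoxy)-3-(3-methylbut-2-en-1-yl)phenyl]ethan-1-one
Conditions: HCl (cat., ca. 0.1 M) in MeOH, 0 °C → rt, stopped at mono-cleavage (TLC)
Reagents that add atoms: none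
Why: Acid-catalysed transacetalisation to methanol cleaves the MOM group ortho to the carbonyl first, because it is twisted between two ortho substituents and the freed phenol is held by a C=O···H–O hydrogen bond (chelation-assisted selective deprotection).

Step 5
Reactants: 1 resorcinol
Product: 11 2,4-dihydroxybenzaldehyde, via N-[(2,4-dihydroxyphenyl)methylidene]-N-methylmethanaminium chloride 10 (not isolated)
Conditions: POCl3 (1.2 equiv), DMF (1.4 equiv), MeCN, −15 °C → rt; then H2O, 50 °C
Reagents that add atoms: N,N-dimethylformamide CN(C)C=O; water O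
Why: Vilsmeier–Haack formylation attacks C4 of resorcinol (para to one OH, ortho to the other), and hydrolysis of the iminium salt gives the aldehyde.

Step 6
Reactants: 11 2,4-dihydroxybenzaldehyde
Product: 12 2,4-bis(methoxymethoxy)benzaldehyde
Conditions: MOMCl (2.6 equiv), K2CO3 (4 equiv), acetone, reflux
Reagents that add atoms: chloromethyl methyl ether (MOMCl) COCCl
Why: Phenoxide O-alkylation protects both hydroxyls, with reflux needed for the hydrogen-bonded 2-OH, giving a base-stable aldehyde for the aldol step.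

Step 7
Reactants: 9 1-[2-hydroxy-4-(methoxymethoxy)-3-(3-methylbut-2-en-1-yl)phenyl]ethan-1-one; 12 2,4-bis(methoxymethoxy)benzaldehyde
Product: 13 (E)-3-[2,4-bis(methoxymethoxy)phenyl]-1-[2-hydroxy-4-(methoxymethoxy)-3-(3-methylbut-2-en-1-yl)phenyl]prop-2-en-1-one
Conditions: KOH (10 equiv), EtOH/H2O, rt, 36 h; then 1 M HCl to pH 6 at 0 °C
Reagents that add atoms: none
Why: Claisen–Schmidt condensation (aldol addition, then E1cB dehydration) gives the thermodynamic (E)-chalcone, and the MOM ethers and the prenyl group are inert to aqueous base.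

Step 8
Reactants: 14 3-methylbut-2-enal
Product: 15 (E)-3-methylbuta-1,3-dien-1-yl acetate
Conditions: Ac2O (1.5 equiv), Et3N (1.5 equiv), DMAP (5 mol %), 80 °C; distillation
Reagents that add atoms: acetic anhydride CC(=O)OC(C)=O
Why: O-acylation of the γ-deprotonated dienolate gives the dienol acetate, which is E at C1=C2 because the Z isomer suffers allylic strain with the 3-methyl group.

Step 9
Reactants: 13 (E)-3-[2,4-bis(methoxymethoxy)phenyl]-1-[2-hydroxy-4-(methoxymethoxy)-3-(3-methylbut-2-en-1-yl)phenyl]prop-2-en-1-one; 15 (E)-3-methylbuta-1,3-dien-1-yl acetate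
Product: 16 (1S,5S,6R)-5-[2,4-bis(methoxymethoxy)phenyl]-6-[2-hydroxy-4-(methoxymethoxy)-3-(3-methylbut-2-en-1-yl)benzoyl]-3-methylcyclohex-2-en-1-yl acetate
Conditions: VANOL (1.2 equiv, the enantiomer that gives the 1S,5S,6R adduct), BH3·THF (1.2 equiv), AcOH (1.2 equiv), THF, rt (complex preformed); then 13 and 15 (4 equiv), PhCF3, rt, 24–48 h; minor exo isomer removed on silica
Reagents that add atoms: none
Why: In this chiral-borate-promoted asymmetric Diels–Alder reaction the 2'-hydroxychalcone chelates boron, which activates it and shields one face (absolute sense at C5/C6), the E-alkene gives the trans C5/C6 relation, the 1-OAc and 3-Me groups both direct the observed regiochemistry, and the endo transition state places OAc at C1 cis to the aroyl group.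

Step 10
Reactants: 11 2,4-dihydroxybenzaldehyde
Product: 17 5-bromo-2,4-dihydroxybenzaldehyde
Conditions: Br2 (1.0 equiv), AcOH, 15 °C → rt
Reagents that add atoms: bromine BrBr
Why: Electrophilic aromatic bromination goes to C5, which is para to the 2-OH, ortho to the 4-OH and less hindered than C3.

Step 11
Reactants: 17 5-bromo-2,4-dihydroxybenzaldehyde
Product: 18 5-bromo-2-hydroxy-4-(methoxymethoxy)benzaldehyde
Conditions: MOMCl (1.05 equiv), K2CO3 (1.2 equiv), acetone, 0 °C → rt
Reagents that add atoms: chloromethyl methyl ether (MOMCl) COCCl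
Why: The 4-OH is more acidic and not hydrogen-bonded to the aldehyde, so it is alkylated selectively and the 2-OH stays free for furan closure.

Step 12
Reactants: 18 5-bromo-2-hydroxy-4-(methoxymethoxy)benzaldehyde
Product: 19 4-bromo-2-(2,2-dibromoethenyl)-5-(methoxymethoxy)phenol
Conditions: CBr4 (2 equiv), PPh3 (4 equiv), Et3N (2 equiv), CH2Cl2, 0 °C
Reagents that add atoms: carbon tetrabromide BrC(Br)(Br)Br
Why: Ramirez (Corey–Fuchs) olefination converts the aldehyde into the gem-dibromoalkene, and Et3N buffers the medium so the MOM ether survives.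

Step 13
Reactants: 19 4-bromo-2-(2,2-dibromoethenyl)-5-(methoxymethoxy)phenol
Product: 20 2,5-dibromo-6-(methoxymethoxy)-1-benzofuran
Conditions: CuI (5 mol %), K3PO4 (2 equiv), THF, 80 °C
Reagents that add atoms: none
Why: Cu-catalysed intramolecular Ullmann-type O-vinylation with the cis bromide closes the furan ring and leaves the 2-bromide, while the aryl bromide is inert under these conditions.

Step 14
Reactants: 2 1,3-bis(methoxymethoxy)benzene
Product: 21 2-[3,5-bis(methoxymethoxy)phenyl]-4,4,5,5-tetramethyl-1,3,2-dioxaborolane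
Conditions: [Ir(OMe)(cod)]2 (1.5 mol %), dtbpy (3 mol %), B2pin2 (0.55 equiv), THF, 80 °C
Reagents that add atoms: bis(pinacolato)diboron CC1(C)OB(B2OC(C)(C)C(C)(C)O2)OC1(C)C
Why: Sterically controlled iridium-catalysed C–H borylation functionalises C5, the only C–H with no ortho substituent.

Step 15
Reactants: 20 2,5-dibromo-6-(methoxymethoxy)-1-benzofuran; 21 2-[3,5-bis(methoxymethoxy)phenyl]-4,4,5,5-tetramethyl-1,3,2-dioxaborolane
Product: 22 2-[3,5-bis(methoxymethoxy)phenyl]-5-bromo-6-(methoxymethoxy)-1-benzofuran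
Conditions: Pd(PPh3)4 (3 mol %), 2 M aq. K2CO3, DME, 70 °C
Reagents that add atoms: none
Why: Site-selective Suzuki–Miyaura coupling occurs at the C2–Br bond (α to the ring oxygen, fast oxidative addition) in preference to the electron-rich C5–Br bond hindered by the ortho OMOM group.

Step 16
Reactants: 22 2-[3,5-bis(methoxymethoxy)phenyl]-5-bromo-6-(methoxymethoxy)-1-benzofuran
Product: 23 2-{2-[3,5-bis(methoxymethoxy)phenyl]-6-(methoxymethoxy)-1-benzofuran-5-yl}-4,4,5,5-tetramethyl-1,3,2-dioxaborolane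
Conditions: B2pin2 (1.3 equiv), Pd(dppf)Cl2 (5 mol %), KOAc (3 equiv), dioxane, 90 °C
Reagents that add atoms: bis(pinacolato)diboron CC1(C)OB(B2OC(C)(C)C(C)(C)O2)OC1(C)C
Why: Miyaura borylation turns the remaining aryl bromide into the pinacol boronate, and KOAc is too weak a base to trigger a second Suzuki coupling.

Step 17
Reactants: 16 (1S,5S,6R)-5-[2,4-bis(methoxymethoxy)phenyl]-6-[2-hydroxy-4-(methoxymethoxy)-3-(3-methylbut-2-en-1-yl)benzoyl]-3-methylcyclohex-2-en-1-yl acetate; 23 2-{2-[3,5-bis(methoxymethoxy)phenyl]-6-(methoxymethoxy)-1-benzofuran-5-yl}-4,4,5,5-tetramethyl-1,3,2-dioxaborolane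
Product: 24 {(1R,2R,6S)-6-[2,4-bis(methoxymethoxy)phenyl]-2-{2-[3,5-bis(methoxymethoxy)phenyl]-6-(methoxymethoxy)-1-benzofuran-5-yl}-4-methylcyclohex-3-en-1-yl}[2-hydroxy-4-(methoxymethoxy)-3-(3-methylbut-2-en-1-yl)phenyl]methanone
Conditions: 23 (1.5 equiv), Pd2(dba)3 (2.5 mol %), SPhos (10 mol %), K3PO4 (3 equiv), degassed THF/H2O 10:1, 40 °C
Reagents that add atoms: none
Why: Proposed new method: Pd(0) ionises the allylic acetate anti (Pd on the face opposite OAc and opposite the aroyl group), the aryl group passes from the boronate to Pd and is reductively eliminated from the metal face onto the less substituted allyl terminus (the former C–OAc carbon, not the methyl-bearing one), so C–O is replaced by C–aryl with inversion and the new stereocentre is trans to the aroyl group (all-trans, 1R,2R,6S), while the 2'-phenoxide formed first by the base turns the ketone into a vinylogous carboxylate and so suppresses E1cB loss of acetate and deprotonation of the π-allyl complex (any O-allylation by this phenoxide is reversible under Pd(0)); the closest known reaction type is the stereoinvertive Pd-catalysed Suzuki–Miyaura allyl–aryl coupling of simple cyclic allylic esters and carbonates with arylboronic acids, not yet shown on a β-acyloxy ketone with two adjacent stereocentres or with a hindered ortho-alkoxy benzofuranyl boronate.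

Step 18
Reactants: 24 {(1R,2R,6S)-6-[2,4-bis(methoxymethoxy)phenyl]-2-{2-[3,5-bis(methoxymethoxy)phenyl]-6-(methoxymethoxy)-1-benzofuran-5-yl}-4-methylcyclohex-3-en-1-yl}[2-hydroxy-4-(methoxymethoxy)-3-(3-methylbut-2-en-1-yl)phenyl]methanone
Product: 25 [(1R,2R,6S)-6-(2,4-dihydroxyphenyl)-2-[2-(3,5-dihydroxyphenyl)-6-hydroxy-1-benzofuran-5-yl]-4-methylcyclohex-3-en-1-yl][2,4-dihydroxy-3-(3-methylbut-2-en-1-yl)phenyl]methanone (CNP0150120.1)
Conditions: 3 M aq. HCl/MeOH/THF (1:6:2), 25–35 °C, Ar, dark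
Reagents that add atoms: none
Why: Acid-catalysed transacetalisation of the six aryl MOM ethers to methanol frees all phenols under conditions mild enough for the prenyl group and the ring alkene, and the all-trans (all-equatorial) triad is the thermodynamic arrangement, so the enolisable ketone α-centre is not at risk.

**Compound list**
1 | resorcinol (benzene-1,3-diol) | Oc1cccc(O)c1 | starting material
2 | 1,3-bis(methoxymethoxy)benzene | COCOc1cccc(OCOC)c1 | intermediate
3 | prenyl bromide (1-bromo-3-methylbut-2-ene) | CC(C)=CCBr | starting material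
4 | [2,6-bis(methoxymethoxy)phenyl]lithium | [Li]c1c(OCOC)cccc1OCOC | intermediate
5 | 1,3-bis(methoxymethoxy)-2-(3-methylbut-2-en-1-yl)benzene | CC(C)=CCc1c(OCOC)cccc1OCOC | intermediate
6 | N-methoxy-N-methylacetamide | CC(=O)N(C)OC | starting material
7 | [2,4-bis(methoxymethoxy)-3-(3-methylbut-2-en-1-yl)phenyl]lithium | [Li]c1ccc(OCOC)c(CC=C(C)C)c1OCOC | intermediate
8 | 1-[2,4-bis(methoxymethoxy)-3-(3-methylbut-2-en-1-yl)phenyl]ethan-1-one | CC(=O)c1ccc(OCOC)c(CC=C(C)C)c1OCOC | intermediate
9 | 1-[2-hydroxy-4-(methoxymethoxy)-3-(3-methylbut-2-en-1-yl)phenyl]ethan-1-one | CC(=O)c1ccc(OCOC)c(CC=C(C)C)c1O | intermediate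
10 | N-[(2,4-dihydroxyphenyl)methylidene]-N-methylmethanaminium chloride | C[N+](C)=Cc1ccc(O)cc1O.[Cl-] | intermediate
11 | 2,4-dihydroxybenzaldehyde | O=Cc1ccc(O)cc1O | intermediate
12 | 2,4-bis(methoxymethoxy)benzaldehyde | COCOc1ccc(C=O)c(OCOC)c1 | intermediate
13 | (E)-3-[2,4-bis(methoxymethoxy)phenyl]-1-[2-hydroxy-4-(methoxymethoxy)-3-(3-methylbut-2-en-1-yl)phenyl]prop-2-en-1-one | CC(C)=CCc1c(OCOC)ccc(C(=O)/C=C/c2ccc(OCOC)cc2OCOC)c1O | intermediate
14 | 3-methylbut-2-enal | CC(C)=CC=O | starting material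
15 | (E)-3-methylbuta-1,3-dien-1-yl acetate | CC(=O)O/C=C/C(C)=C | intermediate
16 | (1S,5S,6R)-5-[2,4-bis(methoxymethoxy)phenyl]-6-[2-hydroxy-4-(methoxymethoxy)-3-(3-methylbut-2-en-1-yl)benzoyl]-3-methylcyclohex-2-en-1-yl acetate | CC(C)=CCc1c(OCOC)ccc(C(=O)[C@@H]2[C@@H](c3ccc(OCOC)cc3OCOC)CC(C)=C[C@@H]2OC(C)=O)c1O | intermediate
17 | 5-bromo-2,4-dihydroxybenzaldehyde | O=Cc1cc(Br)c(O)cc1O | intermediate
18 | 5-bromo-2-hydroxy-4-(methoxymethoxy)benzaldehyde | COCOc1cc(O)c(C=O)cc1Br | intermediate
19 | 4-bromo-2-(2,2-dibromoethenyl)-5-(methoxymethoxy)phenol | COCOc1cc(O)c(C=C(Br)Br)cc1Br | intermediate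
20 | 2,5-dibromo-6-(methoxymethoxy)-1-benzofuran | COCOc1cc2oc(Br)cc2cc1Br | intermediate
21 | 2-[3,5-bis(methoxymethoxy)phenyl]-4,4,5,5-tetramethyl-1,3,2-dioxaborolane | COCOc1cc(OCOC)cc(B2OC(C)(C)C(C)(C)O2)c1 | intermediate
22 | 2-[3,5-bis(methoxymethoxy)phenyl]-5-bromo-6-(methoxymethoxy)-1-benzofuran | COCOc1cc(OCOC)cc(-c2cc3cc(Br)c(OCOC)cc3o2)c1 | intermediate
23 | 2-{2-[3,5-bis(methoxymethoxy)phenyl]-6-(methoxymethoxy)-1-benzofuran-5-yl}-4,4,5,5-tetramethyl-1,3,2-dioxaborolane | COCOc1cc(OCOC)cc(-c2cc3cc(B4OC(C)(C)C(C)(C)O4)c(OCOC)cc3o2)c1 | intermediate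
24 | {(1R,2R,6S)-6-[2,4-bis(methoxymethoxy)phenyl]-2-{2-[3,5-bis(methoxymethoxy)phenyl]-6-(methoxymethoxy)-1-benzofuran-5-yl}-4-methylcyclohex-3-en-1-yl}[2-hydroxy-4-(methoxymethoxy)-3-(3-methylbut-2-en-1-yl)phenyl]methanone | CC(C)=CCc1c(OCOC)ccc(C(=O)[C@@H]2[C@@H](c3ccc(OCOC)cc3OCOC)CC(C)=C[C@H]2c2cc3cc(-c4cc(OCOC)cc(OCOC)c4)oc3cc2OCOC)c1O | intermediate
25 | [(1R,2R,6S)-6-(2,4-dihydroxyphenyl)-2-[2-(3,5-dihydroxyphenyl)-6-hydroxy-1-benzofuran-5-yl]-4-methylcyclohex-3-en-1-yl][2,4-dihydroxy-3-(3-methylbut-2-en-1-yl)phenyl]methanone (CNP0150120.1) | CC(C)=CCc1c(O)ccc(C(=O)[C@@H]2[C@@H](c3ccc(O)cc3O)CC(C)=C[C@H]2c2cc3cc(-c4cc(O)cc(O)c4)oc3cc2O)c1O | target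

**Step count**
Total: 18 steps. Longest linear sequence: 9 steps (5, 10, 11, 12, 13, 15, 16, 17, 18), which is half of the total.

**Three steps most likely to fail, with fallbacks**

Step 17 (the proposed new coupling). Risks are elimination to the dienone, slow transmetalation of the ortho-alkoxy boronate, and protodeboronation. The fallback is the established biomimetic Diels–Alder route. It sets out from bromide 22 (and chalcone 13) and comes back at 24. A Heck reaction of 22 with 2-methylbut-3-en-2-ol (Pd(OAc)2, P(o-tol)3, Et3N, DMF, 100 °C) gives (E)-4-{2-[3,5-bis(methoxymethoxy)phenyl]-6-(methoxymethoxy)-1-benzofuran-5-yl}-2-methylbut-3-en-2-ol F1. Dehydration (MsCl, Et3N, CH2Cl2, 0 °C → rt) gives the dehydroprenyl diene 2-[3,5-bis(methoxymethoxy)phenyl]-6-(methoxymethoxy)-5-[(1E)-3-methylbuta-1,3-dien-1-yl]-1-benzofuran F2. Its (S)-VANOL/BH3-promoted Diels–Alder reaction with 13 gives exo and endo adducts. The exo (all-trans) isomer, separated on silica, is 24.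

Step 9 (asymmetric Diels–Alder with the acetoxy diene). Risks are acetic acid loss from the borate-bound β-acetoxy ketone, modest endo selectivity, and an untested diene in this promoter system. The fallback sets out from 13 and 15 and comes back at 16. A racemic cycloaddition without a boron Lewis acid (silica-supported silver nanoparticles, CH2Cl2, 50 °C, a known activation mode for 2'-hydroxychalcones) gives the endo adduct as a racemate. This is 16 together with its mirror image (1R,5R,6S)-5-[2,4-bis(methoxymethoxy)phenyl]-6-[2-hydroxy-4-(methoxymethoxy)-3-(3-methylbut-2-en-1-yl)benzoyl]-3-methylcyclohex-2-en-1-yl acetate F3. Preparative chiral SFC then delivers 16. Enantiopurity comes from resolution instead of the chiral promoter.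

Step 18 (sixfold MOM removal). Risks are acid-promoted chroman formation from the prenyl group with its ortho phenols and addition of a phenol to the ring alkene. The fallback sets out from 24 and comes back at 25. Treatment with TMSOTf/2,2'-bipyridyl (CH2Cl2, 0 °C → rt) exchanges the aryl MOM ethers for silyl ethers without Brønsted acid. It also silylates the free phenol, giving the heptakis(trimethylsilyl) ether {(1R,2R,6S)-6-[2,4-bis(trimethylsilyloxy)phenyl]-2-{2-[3,5-bis(trimethylsilyloxy)phenyl]-6-(trimethylsilyloxy)-1-benzofuran-5-yl}-4-methylcyclohex-3-en-1-yl}[3-(3-methylbut-2-en-1-yl)-2,4-bis(trimethylsilyloxy)phenyl]methanone F4. Neutral hydrolysis (H2O/THF, rt) then gives 25.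

**Further compounds**
F1 | step 17 | (E)-4-{2-[3,5-bis(methoxymethoxy)phenyl]-6-(methoxymethoxy)-1-benzofuran-5-yl}-2-methylbut-3-en-2-ol | COCOc1cc(OCOC)cc(-c2cc3cc(/C=C/C(C)(C)O)c(OCOC)cc3o2)c1
F2 | step 17 | 2-[3,5-bis(methoxymethoxy)phenyl]-6-(methoxymethoxy)-5-[(1E)-3-methylbuta-1,3-dien-1-yl]-1-benzofuran | COCOc1cc(OCOC)cc(-c2cc3cc(/C=C/C(C)=C)c(OCOC)cc3o2)c1
F3 | step 9 | (1R,5R,6S)-5-[2,4-bis(methoxymethoxy)phenyl]-6-[2-hydroxy-4-(methoxymethoxy)-3-(3-methylbut-2-en-1-yl)benzoyl]-3-methylcyclohex-2-en-1-yl acetate (ent-16) | CC(C)=CCc1c(OCOC)ccc(C(=O)[C@H]2[C@H](c3ccc(OCOC)cc3OCOC)CC(C)=C[C@H]2OC(C)=O)c1O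
F4 | step 18 | {(1R,2R,6S)-6-[2,4-bis(trimethylsilyloxy)phenyl]-2-{2-[3,5-bis(trimethylsilyloxy)phenyl]-6-(trimethylsilyloxy)-1-benzofuran-5-yl}-4-methylcyclohex-3-en-1-yl}[3-(3-methylbut-2-en-1-yl)-2,4-bis(trimethylsilyloxy)phenyl]methanone | CC(C)=CCc1c(O[Si](C)(C)C)ccc(C(=O)[C@@H]2[C@@H](c3ccc(O[Si](C)(C)C)cc3O[Si](C)(C)C)CC(C)=C[C@H]2c2cc3cc(-c4cc(O[Si](C)(C)C)cc(O[Si](C)(C)C)c4)oc3cc2O[Si](C)(C)C)c1O[Si](C)(C)C
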